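**Plan**

1. Atom numbers follow ent-kaurane: ring A = C1–C5/C10; δ-lactone C8–C7(=O)–O–C20–C10–C9; ring C = C8, C9, C11–C14; ring D = C8, C14, C13, C16, C15; C19 is the acetoxymethyl carbon on C4, C6 the aldehyde carbon.
2. Retrosynthesis: (a) C13–C16 is cut and C12–C16 re-made, which takes ring D back to the six-membered ring C8–C15–C16–C12–C13–C14 of a bicyclo[2.2.2]octenone; (b) C8–C14 and C12–C13 are cut (Diels–Alder of a masked o-benzoquinone with a vinyl selenide); (c) C9–C10 (Heck) and the C7–O ester bond; (d) C2–C3 and C4–C5 of ring A (Diels–Alder with methacrolein).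
3. Forward: ring A by catalytic asymmetric Diels–Alder; C20 by methylenation and 1,3-transposition; an ester-tethered Heck reaction closes the δ-lactone and the spiro centre C10; dearomatisation and Diels–Alder give ring C inside a bicyclo[2.2.2]octenone; a radical 1,2-acyl shift contracts it to ring D; then C16=CH2 (Peterson), C11–OH (hydroboration) and unmasking of C15=O and C6HO.
4. Enabling feature: in the bicyclo[2.2.2]oct-5-en-2-one the C16 ketone sits on bridgehead C12 next to the radical site C13, and C12 is allylic to C9=C11, so the acyl shift ends in an allyl radical.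
5. Stereochemistry: C4 from the chiral Lewis acid; C5 from the endo rule; C10 from Heck insertion anti to the C5/C4 substituents; C8 (and with it C13) from cycloaddition on the diene face remote from C5; C9 and C11 from syn hydroboration on the face of the one-carbon bridge C14.

Key step: step 16

Assumption: the (R)-configured oxazaborolidinium ion of step 3 is taken to deliver (1R,2S)-7, as the formyl C–H···O binding model for 2-substituted acroleins predicts; the mirror-image catalyst would be used if the sense were opposite.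

**Route**

Step 1
Reactants: 1 2,2-dimethoxyacetaldehyde (60% in water); 2 1-(triphenyl-λ5-phosphanylidene)propan-2-one
Product: 3 (E)-5,5-dimethoxypent-3-en-2-one
Conditions: CH2Cl2/H2O, rt, 16 h
Reagents that add atoms: none
Why: Wittig olefination with a ketone-stabilised ylide should give the (E)-enone.

Step 2
Reactants: 3 (E)-5,5-dimethoxypent-3-en-2-one
Product: 5 (E)-2-(tert-butyldimethylsilyloxy)-5,5-dimethoxypenta-1,3-diene, via lithium dienolate 4 (not isolated)
Conditions: LiN(iPr)2, THF, −78 °C; then t-BuMe2SiCl, DMPU, −78 °C → 0 °C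
Reagents that add atoms: tert-butyldimethylsilyl chloride CC(C)(C)[Si](C)(C)Cl
Why: Kinetic deprotonation of the methyl ketone gives the cross-conjugated dienolate and O-silylation (silyl enol ether formation) should give the 2-silyloxy diene with the (E) alkene untouched.

Step 3
Reactants: 5 (E)-2-(tert-butyldimethylsilyloxy)-5,5-dimethoxypenta-1,3-diene; 6 methacrolein
Product: 7 (1R,2S)-4-[(tert-butyldimethylsilyl)oxy]-2-(dimethoxymethyl)-1-methylcyclohex-3-ene-1-carbaldehyde
Conditions: (R)-1-(2-methylphenyl)-3,3-diphenyltetrahydro-1H,3H-pyrrolo[1,2-c][1,3,2]oxazaborole (20 mol%) protonated with HN(SO2CF3)2 (17 mol%), CH2Cl2, −78 °C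
Reagents that add atoms: none
Why: Enantioselective Diels–Alder reaction under chiral oxazaborolidinium Lewis acid catalysis, in which the silyloxy group (para rule) and the C5 substituent (ortho rule) both send C4 to C5, the endo transition state places CHO cis to CH(OMe)2 at C5, and the catalyst selects the face of methacrolein and so sets quaternary C4.

Step 4
Reactants: 7 (1R,2S)-4-[(tert-butyldimethylsilyl)oxy]-2-(dimethoxymethyl)-1-methylcyclohex-3-ene-1-carbaldehyde
Product: 8 [(1R,2S)-4-[(tert-butyldimethylsilyl)oxy]-2-(dimethoxymethyl)-1-methylcyclohex-3-en-1-yl]methanol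
Conditions: NaBH4, EtOH, 0 °C
Reagents that add atoms: none
Why: Borohydride reduction takes the aldehyde only, the silyl enol ether and the acetal being inert.

Step 5
Reactants: 8 [(1R,2S)-4-[(tert-butyldimethylsilyl)oxy]-2-(dimethoxymethyl)-1-methylcyclohex-3-en-1-yl]methanol
Product: 9 [(1R,2S)-4-[(tert-butyldimethylsilyl)oxy]-2-(dimethoxymethyl)-1-methylcyclohex-3-en-1-yl]methyl acetate
Conditions: Ac2O, pyridine, DMAP (cat.), CH2Cl2, rt
Reagents that add atoms: acetic anhydride CC(=O)OC(C)=O
Why: DMAP-catalysed acylation of the primary neopentyl alcohol installs the C19 acetate of the target early.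

Step 6
Reactants: 9 [(1R,2S)-4-[(tert-butyldimethylsilyl)oxy]-2-(dimethoxymethyl)-1-methylcyclohex-3-en-1-yl]methyl acetate
Product: 12 [(1R,2R)-2-(dimethoxymethyl)-1-methyl-3-methylidene-4-oxocyclohexyl]methyl acetate, via Mannich base 10 (not isolated), via methiodide salt 11 (not isolated)
Conditions: [CH2=NMe2]I, CH2Cl2, rt; then MeI, rt; then aq. NaHCO3, CH2Cl2, rt
Reagents that add atoms: N,N-dimethylmethylideneammonium iodide C=[N+](C)C.[I-]
Why: Mannich reaction at C10 of the regiodefined silyl enol ether, N-methylation and β-elimination (Eschenmoser methylenation) should give the α-methylene ketone under conditions too mild to move the alkene toward C5.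

Step 7
Reactants: 12 [(1R,2R)-2-(dimethoxymethyl)-1-methyl-3-methylidene-4-oxocyclohexyl]methyl acetate
Product: 13 [(1R,2R)-2-(dimethoxymethyl)-4-hydroxy-1-methyl-3-methylidenecyclohexyl]methyl acetate (both carbinol epimers)
Conditions: NaBH4, CeCl3·7H2O, MeOH, −78 °C
Reagents that add atoms: none
Why: Luche reduction gives clean 1,2-reduction of the enone, and the carbinol configuration is of no consequence because it is lost in the next step.

Step 8
Reactants: 13 [(1R,2R)-2-(dimethoxymethyl)-4-hydroxy-1-methyl-3-methylidenecyclohexyl]methyl acetate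
Product: 14 [(1R,2R)-2-(dimethoxymethyl)-3-(hydroxymethyl)-1-methylcyclohex-3-en-1-yl]methyl acetate
Conditions: Ph3SiOReO3 (2 mol%), Et2O, 0 °C
Reagents that add atoms: none
Why: Rhenium-oxo-catalysed 1,3-transposition of the allylic alcohol ([3,3] shift of the perrhenate ester) should run to the primary alcohol with the trisubstituted ring alkene C10=C1, which moves the oxygen from C1 to C20.

Step 9
Reactants: 15 1-(benzyloxy)-4-bromo-2-methoxybenzene
Product: 17 3-(benzyloxy)-6-bromo-2-methoxybenzoic acid, via aryllithium 16 (not isolated)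
Conditions: LiN(iPr)2, THF, −78 °C; then CO2; then 1 M HCl
Reagents that add atoms: carbon dioxide O=C=O
Why: Directed ortho-lithiation removes the most acidic proton, the one flanked by OMe and Br, and carboxylation of the aryllithium at −78 °C precedes any aryne formation.

Step 10
Reactants: 14 [(1R,2R)-2-(dimethoxymethyl)-3-(hydroxymethyl)-1-methylcyclohex-3-en-1-yl]methyl acetate; 17 3-(benzyloxy)-6-bromo-2-methoxybenzoic acid
Product: 18 [(5R,6R)-5-(acetoxymethyl)-6-(dimethoxymethyl)-5-methylcyclohex-1-en-1-yl]methyl 3-(benzyloxy)-6-bromo-2-methoxybenzoate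
Conditions: PPh3, diisopropyl azodicarboxylate, THF, 0 °C → rt
Reagents that add atoms: none
Why: Mitsunobu esterification uses the hindered 2,6-disubstituted benzoic acid as the nucleophile at the primary allylic carbon, which avoids acylation at a crowded carbonyl group.

Step 11
Reactants: 18 [(5R,6R)-5-(acetoxymethyl)-6-(dimethoxymethyl)-5-methylcyclohex-1-en-1-yl]methyl 3-(benzyloxy)-6-bromo-2-methoxybenzoate
Product: 19 [(1S,5R,6R)-7'-(benzyloxy)-6-(dimethoxymethyl)-8'-methoxy-5-methyl-1'-oxospiro[cyclohex-2-ene-1,4'-isochroman]-5-yl]methyl acetate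
Conditions: Pd(OAc)2 (10 mol%), P(o-tol)3 (20 mol%), Et3N, MeCN, 80 °C
Reagents that add atoms: none
Why: Intramolecular Heck reaction: 6-exo-trig insertion of the aryl–palladium bond into C10=C1 closes the δ-lactone ring and β-hydride loss toward C2 follows, the aryl group entering on the face of C10 opposite to the cis CH(OMe)2 and CH2OAc groups and so setting the spiro centre.

Step 12
Reactants: 19 [(1S,5R,6R)-7'-(benzyloxy)-6-(dimethoxymethyl)-8'-methoxy-5-methyl-1'-oxospiro[cyclohex-2-ene-1,4'-isochroman]-5-yl]methyl acetate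
Product: 20 [(1S,2R,3R)-2-(dimethoxymethyl)-7'-hydroxy-8'-methoxy-3-methyl-1'-oxospiro[cyclohexane-1,4'-isochroman]-3-yl]methyl acetate
Conditions: H2 (1 atm), Pd on carbon (10 wt% Pd), EtOAc, rt
Reagents that add atoms: none
Why: Catalytic hydrogenation saturates the ring A alkene (any positional isomers converge) and cleaves the benzyl ether in one operation.

Step 13
Reactants: 20 [(1S,2R,3R)-2-(dimethoxymethyl)-7'-hydroxy-8'-methoxy-3-methyl-1'-oxospiro[cyclohexane-1,4'-isochroman]-3-yl]methyl acetate
Product: 21 masked o-benzoquinone (6,6-dimethoxycyclohexa-2,4-dienone fused to the spiro δ-lactone)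
Conditions: PhI(OAc)2, MeOH, 0 °C
Reagents that add atoms: methanol CO
Why: Oxidative dearomatisation of the 2-methoxyphenol with capture of methanol at C15 gives the masked o-benzoquinone, whose substituents at C8 and C9 should slow its dimerisation enough for isolation.

Step 14
Reactants: 22 phenylselenenyl bromide; 23 vinylmagnesium bromide
Product: 24 phenyl vinyl selenide
Conditions: THF, −78 °C → rt
Reagents that add atoms: none
Why: Selenenylation of the vinyl Grignard reagent is a standard route to the vinyl selenide.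

Step 15
Reactants: 21 masked o-benzoquinone; 24 phenyl vinyl selenide
Product: 25 13-phenylselanyl bicyclo[2.2.2]octenone adduct (both C13 epimers)
Conditions: 24 (5 equiv), toluene, 110 °C, sealed tube, dark
Reagents that add atoms: none
Why: Inverse-electron-demand Diels–Alder reaction of a masked o-benzoquinone with an electron-rich alkene: the CH2 terminus should bond to C8 (the δ-carbon of the dienone) and the selenium-bearing carbon to the unhindered C12 next to the ketone, on the diene face that carries C1H2 of ring A and not the substituted C5, which sets C8 and C12.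

Step 16
Reactants: 25 13-phenylselanyl bicyclo[2.2.2]octenone adduct
Product: 29 15,15-dimethoxy-16-oxo-17-nor-6,7-seco-ent-kaur-9(11)-ene lactone, via C13 radical 26 (not isolated), via cyclopropyloxy radical 27 (not isolated), via allyl radical 28 (not isolated)
Conditions: Bu3SnH (1.3 equiv) and AIBN (0.2 equiv) added by syringe pump over 8 h, benzene, 80 °C, 0.005 M
Reagents that add atoms: none
Why: The stannyl radical abstracts the phenylseleno group to give the secondary C13 radical 26, which attacks the C16 carbonyl carbon on the adjacent bridgehead C12 (3-exo-trig closure) to give the cyclopropyloxy radical 27; β-scission of the C12–C16 bond then moves the acyl carbon from C12 to C13 and leaves the allyl radical 28, so that the six-membered ring C8–C15–C16–C12–C13–C14 contracts to the five-membered ring D. The closest known reaction type is the radical 1,2-acyl shift of β-keto alkyl radicals (Dowd–Beckwith-type rearrangement), which converts bicyclo[2.2.2]octanone radicals into bicyclo[3.2.1]octanone radicals. Ring D is therefore not closed end to end but arises by 3-exo-trig closure followed by ring opening, and the only new stereocentre, bridgehead C13, can form in one sense only because C16 stays tied to C8 through C15 and migrates suprafacially across the C12–C13 bond. The step needs the acyl shift to outrun hydrogen transfer to 26 and to prevail over 3-exo attack on C11 of the C9=C11 alkene; slow addition keeps the stannane dilute, the α-ketal makes the carbonyl carbon a good radical acceptor, both shifts are reversible and only the acyl shift ends in the allyl-stabilised radical 28 (the competing shift of C11 gives a less stabilised α-keto radical), and 28 should take its hydrogen at the secondary C12 because C9 is flanked by the quaternary C8 and C10.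

Step 17
Reactants: 29 15,15-dimethoxy-16-oxo-17-nor-6,7-seco-ent-kaur-9(11)-ene lactone
Product: 30 16-hydroxy-16-[(trimethylsilyl)methyl] adduct
Conditions: Me3SiCH2MgCl, CeCl3, THF, −78 °C
Reagents that add atoms: (trimethylsilyl)methylmagnesium chloride C[Si](C)(C)C[Mg]Cl
Why: Organocerium 1,2-addition (first stage of a Peterson olefination) should take the non-enolisable C16 ketone in preference to acetate and lactone and masks the future exocyclic methylene as a β-hydroxysilane that borane does not touch.

Step 18
Reactants: 30 16-hydroxy-16-[(trimethylsilyl)methyl] adduct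
Product: 32 11-hydroxy β-hydroxysilane, via C11 alkylborane 31 (not isolated)
Conditions: BH3·THF, THF, 0 °C → rt; then H2O2, aq. NaHCO3, 0 °C
Reagents that add atoms: hydrogen peroxide OO
Why: Hydroboration–oxidation adds H to C9 and OH to C11 syn and anti-Markovnikov from the face of the one-carbon bridge C14, the other face being screened by C15(OMe)2, the C16 substituents and C5 of ring A, which gives axial H9 and equatorial 11-OH as in the target.

Step 19
Reactants: 32 11-hydroxy β-hydroxysilane
Product: 33 target
Conditions: 48% aq. HF, MeCN, 0 °C → rt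
Reagents that add atoms: water O
Why: Acid-mediated Peterson elimination of the β-hydroxysilane gives C16=CH2, and the same acid hydrolyses the C15 dimethyl ketal and the C6 dimethyl acetal to the enone carbonyl and the aldehyde while acetate, lactone and the secondary alcohol persist.

**Compound list**

1 | 2,2-dimethoxyacetaldehyde | COC(OC)C=O | starting material
2 | 1-(triphenyl-λ5-phosphanylidene)propan-2-one | CC(=O)C=P(c1ccccc1)(c1ccccc1)c1ccccc1 | starting material
3 | (E)-5,5-dimethoxypent-3-en-2-one | CC(=O)/C=C/C(OC)OC | intermediate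
4 | lithium (E)-5,5-dimethoxypenta-1,3-dien-2-olate | [Li+].C=C([O-])/C=C/C(OC)OC | intermediate
5 | (E)-2-(tert-butyldimethylsilyloxy)-5,5-dimethoxypenta-1,3-diene | C=C(O[Si](C)(C)C(C)(C)C)/C=C/C(OC)OC | intermediate
6 | methacrolein (2-methylprop-2-enal) | CC(=C)C=O | starting material
7 | (1R,2S)-4-[(tert-butyldimethylsilyl)oxy]-2-(dimethoxymethyl)-1-methylcyclohex-3-ene-1-carbaldehyde (CHO cis to CH(OMe)2) | C1=C(O[Si](C)(C)C(C)(C)C)CC[C@@](C)(C=O)[C@H]1C(OC)OC | intermediate
8 | [(1R,2S)-4-[(tert-butyldimethylsilyl)oxy]-2-(dimethoxymethyl)-1-methylcyclohex-3-en-1-yl]methanol | C1=C(O[Si](C)(C)C(C)(C)C)CC[C@@](C)(CO)[C@H]1C(OC)OC | intermediate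
9 | [(1R,2S)-4-[(tert-butyldimethylsilyl)oxy]-2-(dimethoxymethyl)-1-methylcyclohex-3-en-1-yl]methyl acetate | C1=C(O[Si](C)(C)C(C)(C)C)CC[C@@](C)(COC(C)=O)[C@H]1C(OC)OC | intermediate
10 | Mannich base: 3-[(dimethylamino)methyl] derivative of the 4-oxocyclohexyl acetate (both C3 epimers) | CN(C)CC1C(=O)CC[C@@](C)(COC(C)=O)[C@H]1C(OC)OC | intermediate
11 | methiodide of 10 (trimethylammonium iodide) | [I-].C[N+](C)(C)CC1C(=O)CC[C@@](C)(COC(C)=O)[C@H]1C(OC)OC | intermediate
12 | [(1R,2R)-2-(dimethoxymethyl)-1-methyl-3-methylidene-4-oxocyclohexyl]methyl acetate | C=C1C(=O)CC[C@@](C)(COC(C)=O)[C@H]1C(OC)OC | intermediate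
13 | [(1R,2R)-2-(dimethoxymethyl)-4-hydroxy-1-methyl-3-methylidenecyclohexyl]methyl acetate (both C4 epimers) | C=C1C(O)CC[C@@](C)(COC(C)=O)[C@H]1C(OC)OC | intermediate
14 | [(1R,2R)-2-(dimethoxymethyl)-3-(hydroxymethyl)-1-methylcyclohex-3-en-1-yl]methyl acetate | OCC1=CCC[C@@](C)(COC(C)=O)[C@H]1C(OC)OC | intermediate
15 | 1-(benzyloxy)-4-bromo-2-methoxybenzene | COc1cc(Br)ccc1OCc1ccccc1 | starting material
16 | [3-(benzyloxy)-6-bromo-2-methoxyphenyl]lithium | [Li]c1c(Br)ccc(OCc2ccccc2)c1OC | intermediate
17 | 3-(benzyloxy)-6-bromo-2-methoxybenzoic acid | OC(=O)c1c(Br)ccc(OCc2ccccc2)c1OC | intermediate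
18 | [(5R,6R)-5-(acetoxymethyl)-6-(dimethoxymethyl)-5-methylcyclohex-1-en-1-yl]methyl 3-(benzyloxy)-6-bromo-2-methoxybenzoate | COc1c(OCc2ccccc2)ccc(Br)c1C(=O)OCC1=CCC[C@@](C)(COC(C)=O)[C@H]1C(OC)OC | intermediate
19 | [(1S,5R,6R)-7'-(benzyloxy)-6-(dimethoxymethyl)-8'-methoxy-5-methyl-1'-oxospiro[cyclohex-2-ene-1,4'-isochroman]-5-yl]methyl acetate (aryl trans to CH(OMe)2 and CH2OAc) | COc1c(OCc3ccccc3)ccc2c1C(=O)OC[C@]21C=CC[C@@](C)(COC(C)=O)[C@H]1C(OC)OC | intermediate
20 | [(1S,2R,3R)-2-(dimethoxymethyl)-7'-hydroxy-8'-methoxy-3-methyl-1'-oxospiro[cyclohexane-1,4'-isochroman]-3-yl]methyl acetate | COc1c(O)ccc2c1C(=O)OC[C@]21CCC[C@@](C)(COC(C)=O)[C@H]1C(OC)OC | intermediate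
21 | masked o-benzoquinone: 8',8'-dimethoxy-7'-oxo-7',8'-dihydro derivative of 20 (C16 ketone, C15 dimethyl ketal, diene C12=C11–C9=C8, lactone and ring A unchanged) | COC1(OC)C(=O)C=CC2=C1C(=O)OC[C@]21CCC[C@@](C)(COC(C)=O)[C@H]1C(OC)OC | intermediate
22 | phenylselenenyl bromide | Br[Se]c1ccccc1 | starting material
23 | vinylmagnesium bromide | C=C[Mg]Br | starting material
24 | phenyl vinyl selenide | C=C[Se]c1ccccc1 | intermediate
25 | Diels–Alder adduct: bicyclo[2.2.2]octene with bridgeheads C8 and C12; bridges C15(OMe)2–C16(=O), C9=C11 and C14H2–C13H(SePh); δ-lactone and ring A as in 21; both C13 epimers | O=C1C(OC)(OC)[C@]23CC([Se]c4ccccc4)[C@H]1C=C2[C@@]1(CCC[C@@](C)(COC(C)=O)[C@H]1C(OC)OC)COC3=O | intermediate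
26 | C13 radical of the bicyclo[2.2.2]octenone | O=C1C(OC)(OC)[C@]23C[CH][C@H]1C=C2[C@@]1(CCC[C@@](C)(COC(C)=O)[C@H]1C(OC)OC)COC3=O | intermediate
27 | cyclopropyloxy radical (three-membered ring C12–C13–C16, oxygen radical on C16) | [O][C@]12C(OC)(OC)[C@]34C[C@H]1[C@H]2C=C3[C@@]1(CCC[C@@](C)(COC(C)=O)[C@H]1C(OC)OC)COC4=O | intermediate
28 | allyl radical C12–C11=C9 of the bicyclo[3.2.1]octenone | O=C1C(OC)(OC)[C@]23C[C@H]1[CH]C=C2[C@@]1(CCC[C@@](C)(COC(C)=O)[C@H]1C(OC)OC)COC3=O | intermediate
29 | rearranged ketone: 19-acetoxy-15,15-dimethoxy-16-oxo-17-nor-6,7-seco-ent-kaur-9(11)-ene 7,20-lactone with C6 as dimethyl acetal | O=C1C(OC)(OC)[C@]23C[C@H]1CC=C2[C@@]1(CCC[C@@](C)(COC(C)=O)[C@H]1C(OC)OC)COC3=O | intermediate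
30 | 16-hydroxy-16-[(trimethylsilyl)methyl] derivative of 29 (C16 configuration open, lost later) | C[Si](C)(C)CC1(O)C(OC)(OC)[C@]23C[C@H]1CC=C2[C@@]1(CCC[C@@](C)(COC(C)=O)[C@H]1C(OC)OC)COC3=O | intermediate
31 | C11 alkylborane from 30 (drawn as the monoalkylborane; H9 and boron on the face of C14) | C[Si](C)(C)CC1(O)C(OC)(OC)[C@]23C[C@H]1C[C@@H](B)[C@@H]2[C@@]1(CCC[C@@](C)(COC(C)=O)[C@H]1C(OC)OC)COC3=O | intermediate
32 | 11-hydroxy β-hydroxysilane (C9–H and C11–OH as in the target; C15 ketal and C6 acetal in place) | C[Si](C)(C)CC1(O)C(OC)(OC)[C@]23C[C@H]1C[C@@H](O)[C@@H]2[C@@]1(CCC[C@@](C)(COC(C)=O)[C@H]1C(OC)OC)COC3=O | intermediate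
33 | target | C=C1C(=O)[C@]23C[C@H]1C[C@@H](O)[C@@H]2[C@@]1(CCC[C@@](C)(COC(C)=O)[C@H]1C=O)COC3=O | target

**Step count and risks**

Total step count: 19. Longest linear sequence: 17 steps (steps 1–8, 10–13 and 15–19, from 2,2-dimethoxyacetaldehyde).

The three steps most likely to fail:

Step 11 (Heck cyclisation). Zerovalent palladium may ionise the allylic benzoate to a π-allyl complex and expel the carboxylate, or insertion into the hindered trisubstituted alkene may be too slow. The fallback makes the C9–C10 bond by palladium-catalysed α-arylation of an α-branched aldehyde. It sets out from 14. Hydrogenation (H2, Pd on carbon) gives the saturated alcohol F1 and Dess–Martin oxidation gives the aldehyde F2. Acid 17 is methylated (MeI, K2CO3, DMF) to the methyl ester F3. Pd(OAc)2, rac-2,2'-bis(diphenylphosphino)-1,1'-binaphthyl and Cs2CO3 in dioxane at 80 °C should join F2 and F3 to the α-aryl aldehyde F4, the aryl group entering anti to CH(OMe)2. NaBH4 reduction lets the alkoxide close the lactone onto the methyl ester to give the benzyl ether F5, and hydrogenolysis (H2, Pd on carbon) comes back to the route at 20.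

Step 15 (Diels–Alder of the masked o-benzoquinone). Cycloaddition at the fully substituted diene terminus C8 may be slow, so that regio- or facial selectivity erodes or the dienone decays thermally. The fallback uses a smaller and more electron-rich dienophile and makes the C13 radical by deoxygenation. It sets out from 21. Trimethyl(vinyloxy)silane should give the silyl ether F6, and citric acid in MeOH frees the alcohol F7. 1,1'-Thiocarbonyldiimidazole gives the imidazole-1-carbothioate F8. Bu3SnH and AIBN under slow addition (Barton–McCombie conditions) then generate radical 26, which rearranges as in step 16, and the route is rejoined at 29.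

Step 16 (radical 1,2-acyl shift). Hydrogen transfer to the C13 radical may occur before the shift, or the radical from the competing vinyl shift may be trapped first. The fallback separates the shift from the reduction in a group-transfer chain that has no hydride donor. It sets out from 21. Acrylic acid should add in the normal-demand sense to give the C13 carboxylic acid F9. DCC and N-hydroxypyridine-2-thione give the thiohydroxamate (Barton) ester F10. Visible light in benzene at rt decarboxylates F10 to radical 26, which has time to rearrange fully; allyl radical 28 is then trapped at C12 by the thiocarbonyl group of another molecule of F10 to give the allylic 2-pyridyl sulfide F11. Bu3SnH and AIBN remove the sulfur through the same allyl radical, and the route is rejoined at 29.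

Further compounds
F1 | step 11 | [(1R,2S)-2-(dimethoxymethyl)-3-(hydroxymethyl)-1-methylcyclohexyl]methyl acetate (both C3 epimers) | OCC1CCC[C@@](C)(COC(C)=O)[C@H]1C(OC)OC
F2 | step 11 | [(1R,2S)-2-(dimethoxymethyl)-3-formyl-1-methylcyclohexyl]methyl acetate (both C3 epimers) | O=CC1CCC[C@@](C)(COC(C)=O)[C@H]1C(OC)OC
F3 | step 11 | methyl 3-(benzyloxy)-6-bromo-2-methoxybenzoate | COC(=O)c1c(Br)ccc(OCc2ccccc2)c1OC
F4 | step 11 | methyl 6-[3-(acetoxymethyl)-2-(dimethoxymethyl)-1-formyl-3-methylcyclohexyl]-3-(benzyloxy)-2-methoxybenzoate (aryl trans to CH(OMe)2) | O=C[C@@]1(c2ccc(OCc3ccccc3)c(OC)c2C(=O)OC)CCC[C@@](C)(COC(C)=O)[C@H]1C(OC)OC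
F5 | step 11 | 7'-O-benzyl ether of 20 | COc1c(OCc3ccccc3)ccc2c1C(=O)OC[C@]21CCC[C@@](C)(COC(C)=O)[C@H]1C(OC)OC
F6 | step 15 | 13-(trimethylsilyloxy) analogue of 25 (both C13 epimers) | O=C1C(OC)(OC)[C@]23CC(O[Si](C)(C)C)[C@H]1C=C2[C@@]1(CCC[C@@](C)(COC(C)=O)[C@H]1C(OC)OC)COC3=O
F7 | step 15 | 13-hydroxy analogue of 25 (both C13 epimers) | O=C1C(OC)(OC)[C@]23CC(O)[C@H]1C=C2[C@@]1(CCC[C@@](C)(COC(C)=O)[C@H]1C(OC)OC)COC3=O
F8 | step 15 | 13-O-(imidazole-1-carbothioyl) derivative of F7 | O=C1C(OC)(OC)[C@]23CC(OC(=S)n4ccnc4)[C@H]1C=C2[C@@]1(CCC[C@@](C)(COC(C)=O)[C@H]1C(OC)OC)COC3=O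
F9 | step 16 | 13-carboxylic acid analogue of 25 (both C13 epimers) | O=C1C(OC)(OC)[C@]23CC(C(=O)O)[C@H]1C=C2[C@@]1(CCC[C@@](C)(COC(C)=O)[C@H]1C(OC)OC)COC3=O
F10 | step 16 | 2-thioxopyridin-1(2H)-yl ester of F9 | O=C1C(OC)(OC)[C@]23CC(C(=O)ON4C=CC=CC4=S)[C@H]1C=C2[C@@]1(CCC[C@@](C)(COC(C)=O)[C@H]1C(OC)OC)COC3=O
F11 | step 16 | 12-(pyridin-2-ylsulfanyl) derivative of 29 (both C12 epimers) | O=C1C(OC)(OC)[C@]23C[C@H]1C(Sc4ccccn4)C=C2[C@@]1(CCC[C@@](C)(COC(C)=O)[C@H]1C(OC)OC)COC3=O
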